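**Retrosynthetic overview**
1. The target is reached by fluoride desilylation of its (3S)-5,7,3'-tris-silyl ether. That ether is disconnected at O1–C2 (and C3–H) to an open α-aryl vinyl ketone, a 2-aryl-1-(2-hydroxy-4,6-bis-silyloxyphenyl)prop-2-en-1-one.
2. Feature used: in ring C, C2 is an unsubstituted CH2 between O1 and the only stereocentre C3, and ring A carries equivalent oxygens on both carbons flanking the acyl-bearing carbon C4a (C5 and C8a), so either can become O1. One of them is kept as a silyl ether. With both free, one hydroxyl would always be unchelated and would close without catalyst; the single free hydroxyl is locked to C4=O by a hydrogen bond and closes only when the catalyst deprotonates it.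
3. The vinyl ketone comes from a deoxybenzoin by Mannich methylenation (C2 from the iminium salt) and removal of a temporary MOM group. The deoxybenzoin comes from palladium-catalysed α-arylation of a protected 2,4,6-trihydroxyacetophenone with the ring B aryl bromide (C3–C1' bond).
4. The ring B bromide is made from 2,4,6-tribromoanisole by two successive ortho-selective halogen–metal exchanges (prenyl in, then hydroxyl in).
5. Ring order: rings A and B are bought as benzene rings; ring C is the only ring formed, by 6-endo-trig oxa-Michael closure with catalyst-controlled protonation.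

Key step: step 9

Assumption (chemistry): the pseudoenantiomer of the squaramide (quinine- or quinidine-derived) is chosen so that the 3S product is formed; the sense is checked on the first run.

**Step 1**
Reactants: 1 2,4,6-tribromoanisole; 2 prenyl bromide (1-bromo-3-methylbut-2-ene)
Product: 4 1,5-dibromo-2-methoxy-3-(3-methylbut-2-en-1-yl)benzene, via arylmagnesium chloride 3 (not isolated)
Conditions: i-PrMgCl·LiCl, THF, 0 °C → rt; then CuBr·SMe2 (5 mol %), 2, 0 °C → rt
Reagents that add atoms: prenyl bromide, CC(C)=CCBr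
Why: Bromine–magnesium exchange takes place at one of the two equivalent bromines ortho to the methoxy group (the ortho arylmagnesium is stabilised by the neighbouring oxygen), and copper-catalysed allylic substitution of the aryl Grignard reagent on prenyl bromide occurs at the unhindered primary carbon because the other allyl terminus is fully substituted.

**Step 2**
Reactants: 4 1,5-dibromo-2-methoxy-3-(3-methylbut-2-en-1-yl)benzene
Product: 7 5-bromo-2-methoxy-3-(3-methylbut-2-en-1-yl)phenol, via aryllithium 5 (not isolated), via dimethyl arylboronate 6 (not isolated)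
Conditions: n-BuLi, THF, −78 °C; B(OMe)3, −78 °C → rt; then 30 % H2O2, aq NaOH, 0 °C
Reagents that add atoms: hydrogen peroxide, OO
Why: Bromine–lithium exchange again selects the bromine ortho to the methoxy group over the para one (the behaviour known for 2,4-dibromoanisole), the aryllithium is borylated, and alkaline peroxide oxidation of the boronate (1,2-aryl shift from boron to oxygen) should give the phenol without touching the trisubstituted alkene.

**Step 3**
Reactants: 7 5-bromo-2-methoxy-3-(3-methylbut-2-en-1-yl)phenol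
Product: 8 [5-bromo-2-methoxy-3-(3-methylbut-2-en-1-yl)phenoxy](tert-butyl)dimethylsilane
Conditions: TBSCl, imidazole, DMF, rt
Reagents that add atoms: tert-butyldimethylsilyl chloride, CC(C)(C)[Si](C)(C)Cl
Why: Standard imidazole-mediated O-silylation of a phenol; the TBS ether masks O3' through the enolate steps and falls to fluoride at the end.

**Step 4**
Reactants: 9 2,4,6-trihydroxyacetophenone
Product: 10 1-[2-hydroxy-4,6-bis(triisopropylsilyloxy)phenyl]ethanone
Conditions: TIPSCl (2.2 equiv), imidazole, DMF, 0 °C → rt
Reagents that add atoms: triisopropylsilyl chloride, CC(C)[Si](Cl)(C(C)C)C(C)C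
Why: Imidazole-mediated silylation should stop after two hydroxyls because the last one is held by a hydrogen bond to the acetyl carbonyl, the usual selectivity of 2,4,6-trihydroxyaryl ketones; the bulky TIPS ethers are chosen to withstand the later basic steps.

**Step 5**
Reactants: 10 1-[2-hydroxy-4,6-bis(triisopropylsilyloxy)phenyl]ethanone
Product: 11 1-[2-(methoxymethoxy)-4,6-bis(triisopropylsilyloxy)phenyl]ethanone
Conditions: NaH, THF, 0 °C; MOMCl, 0 °C → rt
Reagents that add atoms: chloromethyl methyl ether, COCCl
Why: Williamson O-alkylation of the sodium phenoxide with chloromethyl methyl ether; NaH is needed to break the hydrogen bond of the chelated hydroxyl, and the acetal is a temporary block that mild acid can remove later.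

**Step 6**
Reactants: 11 1-[2-(methoxymethoxy)-4,6-bis(triisopropylsilyloxy)phenyl]ethanone; 8 [5-bromo-2-methoxy-3-(3-methylbut-2-en-1-yl)phenoxy](tert-butyl)dimethylsilane
Product: 12 2-[3-(tert-butyldimethylsilyloxy)-4-methoxy-5-(3-methylbut-2-en-1-yl)phenyl]-1-[2-(methoxymethoxy)-4,6-bis(triisopropylsilyloxy)phenyl]ethanone
Conditions: Pd2(dba)3 (2.5 mol %), Xantphos (6 mol %), K3PO4, toluene, 80 °C
Reagents that add atoms: none
Why: Palladium-catalysed α-arylation of a methyl ketone with an aryl bromide (Buchwald–Hartwig ketone arylation) forms the C3–C1' bond; the wide-bite-angle bisphosphine favours monoarylation and the phosphate base is chosen to spare the aryl silyl ethers.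

**Step 7**
Reactants: 12 the deoxybenzoin of step 6; 13 dimethylmethyleneammonium iodide
Product: 16 2-[3-(tert-butyldimethylsilyloxy)-4-methoxy-5-(3-methylbut-2-en-1-yl)phenyl]-1-[2-(methoxymethoxy)-4,6-bis(triisopropylsilyloxy)phenyl]prop-2-en-1-one, via Mannich base 14 (not isolated), via trimethylammonium iodide 15 (not isolated)
Conditions: LiN(SiMe3)2, THF, −78 °C; 13, −78 → 0 °C; NH4Cl work-up; crude amine, MeI, MeCN, rt; then aq NaHCO3, CH2Cl2, 0 °C → rt
Reagents that add atoms: dimethylmethyleneammonium iodide, C=[N+](C)C.[I-]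
Why: Mannich aminomethylation of the only possible enolate (benzylic CH2) with the iminium salt, N-methylation and E1cB loss of trimethylamine give the α-methylene ketone that supplies C2; both oxygens ortho to the carbonyl are blocked, so the enone cannot close.

**Step 8**
Reactants: 16 the MOM-protected vinyl ketone of step 7
Product: 17 2-[3-(tert-butyldimethylsilyloxy)-4-methoxy-5-(3-methylbut-2-en-1-yl)phenyl]-1-[2-hydroxy-4,6-bis(triisopropylsilyloxy)phenyl]prop-2-en-1-one
Conditions: NaHSO4·SiO2, CH2Cl2, 0 °C → rt; filtration, no basic work-up; used at once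
Reagents that add atoms: none
Why: Acid-catalysed hydrolysis of the only acetal, an aryl methoxymethyl ether made labile by the ortho carbonyl, on a solid acid in an aprotic solvent; the phenol that appears is tied to the carbonyl by a hydrogen bond and should not add to the enone without a base, and filtration removes the acid so that no basic work-up is needed.

**Step 9**
Reactants: 17 the 2-hydroxyaryl vinyl ketone of step 8
Product: 18 (3S)-3-[3-(tert-butyldimethylsilyloxy)-4-methoxy-5-(3-methylbut-2-en-1-yl)phenyl]-5,7-bis(triisopropylsilyloxy)chroman-4-one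
Conditions: N-[3,5-bis(trifluoromethyl)phenyl]squaramide of 9-amino-9-deoxy-epi-quinine or 9-amino-9-deoxy-epi-quinidine (C32H28F6N4O3, 10 mol %, the pseudoenantiomer that furnishes 3S), CH2Cl2/toluene, 0.02 M, −40 °C; AcOH quench at −40 °C; silica filtration
Reagents that add atoms: none
Why: Proposed new method: the quinuclidine nitrogen of the catalyst takes the proton of the single carbonyl-chelated hydroxyl of ring A while the squaramide N–H bonds hold the carbonyl oxygen, the phenoxide adds to the unsubstituted CH2 terminus to form O1–C2, and the quinuclidinium N–H then gives its proton to C3 of the squaramide-bound enolate. The closest known reaction types are the racemic amine-mediated closure of 2'-hydroxy α-methylene deoxybenzoins to isoflavanones and bifunctional amine–squaramide or amine–thiourea hetero-Michael addition with enantioselective protonation of α-substituted acceptors. Ring C closes in the 6-endo-trig mode. C3, the only new stereocentre, is set by the catalyst, which decides the enolate face that receives the proton inside the chiral ion pair; no substrate stereocentre takes part. The step needs the catalysed, face-selective protonation to outrun uncatalysed closure and later enolisation of the product: the hydrogen bond of the only free ortho hydroxyl keeps the neutral substrate from closing without a base, the silyl ether on the other ortho oxygen removes the unchelated hydroxyl that would close on its own, and low temperature with an acid quench protects the product. Because the acceptor terminus is unsubstituted no second stereocentre arises, and because the two ortho oxygens of ring A are equivalent it does not matter which one closes.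

**Step 10**
Reactants: 18 the (3S)-tris-silyl isoflavanone of step 9
Product: 19 (3S)-5,7,3'-trihydroxy-4'-methoxy-5'-prenylisoflavanone
Conditions: Et3N·3HF (excess), THF, 0 °C → rt
Reagents that add atoms: none
Why: Fluoride cleavage of the three aryl silyl ethers under mildly acidic conditions (the two on ring A are activated by the C4 carbonyl); no base able to enolise C3 is present, so the configuration set in step 9 should be kept.

**Compound list**
1 | 2,4,6-tribromoanisole | COc1c(Br)cc(Br)cc1Br | starting material
2 | prenyl bromide (1-bromo-3-methylbut-2-ene) | CC(C)=CCBr | starting material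
3 | (3,5-dibromo-2-methoxyphenyl)magnesium chloride (LiCl complex) | COc1c([Mg]Cl)cc(Br)cc1Br | intermediate (not isolated)
4 | 1,5-dibromo-2-methoxy-3-(3-methylbut-2-en-1-yl)benzene | COc1c(Br)cc(Br)cc1CC=C(C)C | intermediate
5 | [5-bromo-2-methoxy-3-(3-methylbut-2-en-1-yl)phenyl]lithium | COc1c([Li])cc(Br)cc1CC=C(C)C | intermediate (not isolated)
6 | dimethyl [5-bromo-2-methoxy-3-(3-methylbut-2-en-1-yl)phenyl]boronate | COc1c(B(OC)OC)cc(Br)cc1CC=C(C)C | intermediate (not isolated)
7 | 5-bromo-2-methoxy-3-(3-methylbut-2-en-1-yl)phenol | COc1c(O)cc(Br)cc1CC=C(C)C | intermediate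
8 | [5-bromo-2-methoxy-3-(3-methylbut-2-en-1-yl)phenoxy](tert-butyl)dimethylsilane | COc1c(O[Si](C)(C)C(C)(C)C)cc(Br)cc1CC=C(C)C | intermediate
9 | 2,4,6-trihydroxyacetophenone | CC(=O)c1c(O)cc(O)cc1O | starting material
10 | 1-[2-hydroxy-4,6-bis(triisopropylsilyloxy)phenyl]ethanone | CC(=O)c1c(O)cc(O[Si](C(C)C)(C(C)C)C(C)C)cc1O[Si](C(C)C)(C(C)C)C(C)C | intermediate
11 | 1-[2-(methoxymethoxy)-4,6-bis(triisopropylsilyloxy)phenyl]ethanone | CC(=O)c1c(OCOC)cc(O[Si](C(C)C)(C(C)C)C(C)C)cc1O[Si](C(C)C)(C(C)C)C(C)C | intermediate
12 | 2-[3-(tert-butyldimethylsilyloxy)-4-methoxy-5-(3-methylbut-2-en-1-yl)phenyl]-1-[2-(methoxymethoxy)-4,6-bis(triisopropylsilyloxy)phenyl]ethanone | COc1c(O[Si](C)(C)C(C)(C)C)cc(CC(=O)c2c(OCOC)cc(O[Si](C(C)C)(C(C)C)C(C)C)cc2O[Si](C(C)C)(C(C)C)C(C)C)cc1CC=C(C)C | intermediate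
13 | dimethylmethyleneammonium iodide | C=[N+](C)C.[I-] | starting material
14 | racemic 3-(dimethylamino)-2-[3-(tert-butyldimethylsilyloxy)-4-methoxy-5-(3-methylbut-2-en-1-yl)phenyl]-1-[2-(methoxymethoxy)-4,6-bis(triisopropylsilyloxy)phenyl]propan-1-one | COc1c(O[Si](C)(C)C(C)(C)C)cc(C(CN(C)C)C(=O)c2c(OCOC)cc(O[Si](C(C)C)(C(C)C)C(C)C)cc2O[Si](C(C)C)(C(C)C)C(C)C)cc1CC=C(C)C | intermediate (not isolated)
15 | N-methyl ammonium iodide of 14 | COc1c(O[Si](C)(C)C(C)(C)C)cc(C(C[N+](C)(C)C)C(=O)c2c(OCOC)cc(O[Si](C(C)C)(C(C)C)C(C)C)cc2O[Si](C(C)C)(C(C)C)C(C)C)cc1CC=C(C)C.[I-] | intermediate (not isolated)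
16 | 2-[3-(tert-butyldimethylsilyloxy)-4-methoxy-5-(3-methylbut-2-en-1-yl)phenyl]-1-[2-(methoxymethoxy)-4,6-bis(triisopropylsilyloxy)phenyl]prop-2-en-1-one | C=C(C(=O)c1c(OCOC)cc(O[Si](C(C)C)(C(C)C)C(C)C)cc1O[Si](C(C)C)(C(C)C)C(C)C)c1cc(O[Si](C)(C)C(C)(C)C)c(OC)c(CC=C(C)C)c1 | intermediate
17 | 2-[3-(tert-butyldimethylsilyloxy)-4-methoxy-5-(3-methylbut-2-en-1-yl)phenyl]-1-[2-hydroxy-4,6-bis(triisopropylsilyloxy)phenyl]prop-2-en-1-one | C=C(C(=O)c1c(O)cc(O[Si](C(C)C)(C(C)C)C(C)C)cc1O[Si](C(C)C)(C(C)C)C(C)C)c1cc(O[Si](C)(C)C(C)(C)C)c(OC)c(CC=C(C)C)c1 | intermediate (key-step precursor)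
18 | (3S)-3-[3-(tert-butyldimethylsilyloxy)-4-methoxy-5-(3-methylbut-2-en-1-yl)phenyl]-5,7-bis(triisopropylsilyloxy)chroman-4-one | COc1c(O[Si](C)(C)C(C)(C)C)cc([C@H]2COc3cc(O[Si](C(C)C)(C(C)C)C(C)C)cc(O[Si](C(C)C)(C(C)C)C(C)C)c3C2=O)cc1CC=C(C)C | intermediate (key-step product)
19 | (3S)-5,7,3'-trihydroxy-4'-methoxy-5'-prenylisoflavanone | COc1c(O)cc([C@H]2COc3cc(O)cc(O)c3C2=O)cc1CC=C(C)C | target

**Totals and risks**
Total step count: 10. Longest linear sequence: 8 steps (steps 1, 2, 3, 6, 7, 8, 9, 10).

Steps most likely to fail: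

1. Step 9 (bears the new-method label). What may go wrong: closure through an uncatalysed or simple amine-base pathway that outruns the catalyst-bound one, or loss of enantiopurity by enolisation of the product before the quench. Fallback, setting out from 17 and coming back at 18: 17 is closed with a catalytic amount of Et3N in CH2Cl2 at rt, the known amine-mediated oxa-Michael closure, to give the racemic tris-silyl isoflavanone F1. Preparative HPLC on a cellulose tris(3,5-dimethylphenylcarbamate) phase separates the enantiomers; the 3S enantiomer is 18, and the 3R enantiomer is racemised with DBU and recycled.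

2. Step 8. What may go wrong: acid-promoted ring closure, or addition of water or other nucleophiles to the enone, while the acetal is being hydrolysed. Fallback, setting out from 8 and coming back at 17, so that no deprotection is ever run beside the enone:
 - Bromine–lithium exchange of 8 (n-BuLi, THF, −78 °C) gives the aryllithium F2, which is acetylated with N-methoxy-N-methylacetamide to the ring B acetophenone F3.
 - Condensation with 2,4,6-triisopropylbenzenesulfonyl hydrazide gives the sulfonylhydrazone F4, and the Shapiro reaction (n-BuLi, 2 equiv, THF, −78 → 0 °C) turns it into the 1-arylvinyllithium F5.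
 - F5 adds to 2-hydroxy-4,6-bis(triisopropylsilyloxy)benzaldehyde F6 (from purchased 2,4,6-trihydroxybenzaldehyde with TIPSCl and imidazole, used as its lithium phenoxide) to give the allylic alcohol F7.
 - MnO2 in CH2Cl2 oxidises the benzylic allylic alcohol to 17 under neutral conditions.

3. Step 6. What may go wrong: transfer of the ortho silyl group from oxygen to the enolate oxygen, or loss of aryl silyl ethers, under the basic coupling at 80 °C; sluggish arylation of the hindered ketone or over-arylation. Fallback, setting out from 11 and 8 and coming back at 12, with the polarity of the coupling reversed and the enolate made only at low temperature: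
 - Ketone 11 is converted into its trimethylsilyl enol ether F8 (LiN(SiMe3)2, Me3SiCl, THF, −78 °C) and brominated with N-bromosuccinimide at −78 °C to the α-bromo ketone F9.
 - Bromide 8 is turned into the pinacol boronate F10 by Miyaura borylation (bis(pinacolato)diboron, Pd(dppf)Cl2, KOAc, dioxane, 80 °C).
 - Suzuki–Miyaura coupling of F9 with F10 (Pd(OAc)2, tri(1-naphthyl)phosphine, K3PO4·H2O, THF, rt) gives 12.

**Further compounds**
F1 | step 9 | racemic 3-[3-(tert-butyldimethylsilyloxy)-4-methoxy-5-(3-methylbut-2-en-1-yl)phenyl]-5,7-bis(triisopropylsilyloxy)chroman-4-one | COc1c(O[Si](C)(C)C(C)(C)C)cc(C2COc3cc(O[Si](C(C)C)(C(C)C)C(C)C)cc(O[Si](C(C)C)(C(C)C)C(C)C)c3C2=O)cc1CC=C(C)C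
F2 | step 8 | [3-(tert-butyldimethylsilyloxy)-4-methoxy-5-(3-methylbut-2-en-1-yl)phenyl]lithium | COc1c(O[Si](C)(C)C(C)(C)C)cc([Li])cc1CC=C(C)C
F3 | step 8 | 1-[3-(tert-butyldimethylsilyloxy)-4-methoxy-5-(3-methylbut-2-en-1-yl)phenyl]ethanone | COc1c(O[Si](C)(C)C(C)(C)C)cc(C(C)=O)cc1CC=C(C)C
F4 | step 8 | 2,4,6-triisopropylbenzenesulfonylhydrazone of F3 | COc1c(O[Si](C)(C)C(C)(C)C)cc(C(C)=NNS(=O)(=O)c2c(C(C)C)cc(C(C)C)cc2C(C)C)cc1CC=C(C)C
F5 | step 8 | {1-[3-(tert-butyldimethylsilyloxy)-4-methoxy-5-(3-methylbut-2-en-1-yl)phenyl]vinyl}lithium | COc1c(O[Si](C)(C)C(C)(C)C)cc(C(=C)[Li])cc1CC=C(C)C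
F6 | step 8 | 2-hydroxy-4,6-bis(triisopropylsilyloxy)benzaldehyde | O=Cc1c(O)cc(O[Si](C(C)C)(C(C)C)C(C)C)cc1O[Si](C(C)C)(C(C)C)C(C)C
F7 | step 8 | racemic 2-[3-(tert-butyldimethylsilyloxy)-4-methoxy-5-(3-methylbut-2-en-1-yl)phenyl]-1-[2-hydroxy-4,6-bis(triisopropylsilyloxy)phenyl]prop-2-en-1-ol | C=C(C(O)c1c(O)cc(O[Si](C(C)C)(C(C)C)C(C)C)cc1O[Si](C(C)C)(C(C)C)C(C)C)c1cc(O[Si](C)(C)C(C)(C)C)c(OC)c(CC=C(C)C)c1
F8 | step 6 | trimethyl({1-[2-(methoxymethoxy)-4,6-bis(triisopropylsilyloxy)phenyl]vinyl}oxy)silane | C=C(O[Si](C)(C)C)c1c(OCOC)cc(O[Si](C(C)C)(C(C)C)C(C)C)cc1O[Si](C(C)C)(C(C)C)C(C)C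
F9 | step 6 | 2-bromo-1-[2-(methoxymethoxy)-4,6-bis(triisopropylsilyloxy)phenyl]ethanone | BrCC(=O)c1c(OCOC)cc(O[Si](C(C)C)(C(C)C)C(C)C)cc1O[Si](C(C)C)(C(C)C)C(C)C
F10 | step 6 | tert-butyl[2-methoxy-3-(3-methylbut-2-en-1-yl)-5-(4,4,5,5-tetramethyl-1,3,2-dioxaborolan-2-yl)phenoxy]dimethylsilane | COc1c(O[Si](C)(C)C(C)(C)C)cc(B2OC(C)(C)C(C)(C)O2)cc1CC=C(C)C
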